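The earlier runs and the new flask are simulated for substances that don't exist; noise was put on by code.

At 15 d I take the target in every flask as levelled off: the larch run reads 87% at 8.00 d and 87% at 10.0 d, and the asked time lies later than that last reading, so I ask where the target stops in each flask, not how fast it gets there.

| flask | substrate | partner | capture agent | remark | time |
|---|---|---|---|---|---|
| birch | 3.7 mM | 19 mM | 1 mM | run made earlier |  |
| larch | 16 mM | 19 mM | 1 mM | run made earlier |  |
| elm | 20 mM | 19 mM | 1.3 mM | run made earlier |  |
| Friday's | 20 mM | 10.0 mM | 0.300 mM |  | 15 d |
| Saturday's | 20 mM | 60.0 mM | 3.00 mM |  | 15 d |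
| Wednesday's | 12 mM | 60.0 mM | 1.00 mM |  | 15 d |
| Monday's | 20 mM | 19.0 mM | 1.00 mM |  | 15 d |
| Sunday's | 5.0 mM | 60.0 mM | 3.00 mM |  | 15 d |

- birch (time / d: target / %): 1.67: 59; 3.00: 87; 5.00: 97; 6.00: 95; 8.00: 98; 10.0: 98
- larch (time / d: target / %): 0.625: 13; 1.67: 41; 3.00: 67; 5.00: 82; 6.00: 82; 8.00: 87; 10.0: 87
- elm (time / d: target / %): 0.833: 19; 1.67: 39; 3.00: 58; 6.00: 78; 10.0: 83

(standard deviation of a reading: 1.5 percentage points)



- the flasks put in order of amount of target, in percent of the substrate charged, best first, at 15 d (Friday's / Saturday's / Wednesday's / Monday's / Sunday's)
- the amount of target, in percent of the substrate charged of the flask you put first, at 15 d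
- the amount of target, in percent of the substrate charged of the flask you put last, at 15 d

At the same partner, the last readings fall as substrate rises: 98% in birch, 87% in larch, 83% in elm. I therefore fold the charges into one ratio, substrate over partner, and larch and elm together give 0.158: this loss number, the share of the substrate charged that misses the target per unit of that ratio, puts the target at one minus loss number times ratio.

If each target takes one partner, a ceiling stands beside that line, partner over substrate, and control changes hands between Monday's and Friday's. Monday's line, 83.3%, lies under its ceiling of 95.0%, but Friday's line, 68.3%, lies over its ceiling of 50.0%, so on Friday's partner is the limiting reagent. Sunday's gives 98.7%, Wednesday's 96.8%, Saturday's 94.7%.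

Is one number enough? Birch, left out of the reckoning, gets 96.9% from the line, a gap of 1.1 percentage points against a scatter of 1.5 points. Elm, with 1.3 mM of capture agent, gives 0.161 per unit of ratio and larch, with 1 mM, gives 0.154, so I add no term for capture agent. But the runs hold partner at 19 mM, so the partner in my ratio is an assumption.

The forecast reads Sunday's > Saturday's > Wednesday's > Monday's > Friday's, with 99.5% first and 45% last; of Saturday's and Wednesday's it says “I favour Saturday's for its extra capture agent”. My line parts from it there, with Wednesday's above Saturday's.

The flask gives Sunday's > Wednesday's > Saturday's > Monday's > Friday's, with 98.2% first and 49.9% last, and Wednesday's 96.2% stands above Saturday's 93.3%.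

    substrate ⇌ open intermediate (K = 0.630, k = 0.00150 min⁻¹)
    partner → second intermediate (k = 4.10 × 10⁻⁴ min⁻¹)
    open intermediate + second intermediate → target (k = 0.210 M⁻¹ min⁻¹)
    open intermediate + capture agent → trapped intermediate (k = 0.00400 M⁻¹ min⁻¹)
    substrate + open intermediate → side product (k = 0.0100 M⁻¹ min⁻¹)

By 7.50 d Friday's has partner down to 1.19% of its charge, with target at 47.9% of the substrate. From there to 15.0 d target reaches 49.9% while substrate and open intermediate go on forming side product, which rises from 25.9% to 30.8%. Now take Sunday's with substrate raised to 20 mM, which is Saturday's charge: the ratio 0.333 and the loss number 0.158 give 94.7%, and the computed flask gives 93.3%, with 6.34% as side product.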